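**Strategy.** Ring B (N1', C2'–C5') is disconnected at N1'–C5' and C2'–C3'. Its N1'=C2' unit already carries ring A at C2', so it is taken from the nitrile of pyrrole-2-carbonitrile. C3'–C4'–C5' are the three carbons of a 1,3-zwitterion released by Me3SiOTf from a donor–acceptor cyclopropane, ethyl 2-ethoxycyclopropane-1-carboxylate. One operation forms both bonds, closes ring B and aromatises it by loss of ethanol, giving the 2,2'-bipyrrole core with an ester at C3'. That ester is then stripped by saponification–decarboxylation, and the six free positions C3, C4, C5, C3', C4' and C5' are brominated in the last step.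

Key step: step 2

Remarks on the chemistry: the target is the achiral 3,3',4,4',5,5'-hexabromo-1H,1'H-2,2'-bipyrrole (C8H2Br6N2). Atom labels in the text: ring A = N1, C2–C5 (from the nitrile partner); ring B = N1', C2'–C5' (made in the key step, ester at C3'); systematic names keep their own locants. The cyclopropane is used as the racemic trans/cis mixture that the cyclopropanation delivers (trans isomer drawn); both of its stereocentres disappear in the key step.

**Step 1**
Reactants: 1 ethyl vinyl ether; 2 ethyl diazoacetate
Product: 3 ethyl (1R*,2R*)-2-ethoxycyclopropane-1-carboxylate (racemic trans isomer drawn, racemic cis isomer alongside)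
Conditions: Rh2(OAc)4 (0.5 mol %), 1 (5 equiv), Et2O, 2 added over 8 h, rt
Reagents that add atoms: none
Why: Rhodium-carbenoid cyclopropanation of an electron-rich alkene, in which slow addition of 2 to excess 1 keeps carbene dimerisation down; the two new stereocentres form without control as a racemic trans/cis mixture, which is acceptable because step 2 erases both.

**Step 2**
Reactants: 3 ethyl 2-ethoxycyclopropane-1-carboxylate (1.5 equiv); 4 1H-pyrrole-2-carbonitrile
Product: 6 ethyl 1H,1'H-2,2'-bipyrrole-3-carboxylate, via ethoxypyrroline ester 5 (not isolated)
Conditions: Me3SiOTf (1.1 equiv), MeNO2, −25 °C to rt; aq NaHCO3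
Reagents that add atoms: none
Why: Me3SiOTf silylates the ester carbonyl of 3 and the polarised C1–C2 cyclopropane bond ionises to an oxocarbenium ion tethered through CH2 to a silyl ketene acetal; the nitrile nitrogen of 4 adds to the oxocarbenium carbon in a Ritter-type step (N1'–C5') and the ketene acetal carbon then attacks the nitrilium carbon (C2'–C3') to give 5, which loses ethanol under the acidic conditions and tautomerises to the aromatic ring B of 6. The closest known reaction type is the Me3SiOTf-mediated formal [3+2] cycloaddition of 2-alkoxycyclopropane carboxylates with nitriles, which tolerates 2-cyanopyrroles and so delivers 2,2'-bipyrroles. Ring B closes in a 5-endo-dig mode on the linear nitrilium ion. No lasting stereocentre is created: cis- and trans-3 open to the same achiral zwitterion equivalent, and the two stereocentres of 5 vanish on aromatisation. The step needs regioselectivity, which the polarity of the dipole fixes (nitrogen to the alkoxy-bearing carbon, nitrile carbon to the ester-bearing carbon), and chemoselectivity for the nitrile over the C–H positions of ring A, which the electron-withdrawing cyano group and the low temperature secure.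

**Step 3**
Reactants: 6 ethyl 1H,1'H-2,2'-bipyrrole-3-carboxylate
Product: 8 1H,1'H-2,2'-bipyrrole, via sodium bipyrrole-3-carboxylate 7 (not isolated)
Conditions: NaOH (10 equiv), HOCH2CH2OH (wet), 190 °C, Ar
Reagents that add atoms: none
Why: One-pot saponification and protodecarboxylation in hot alkaline glycol, the classical way of stripping ester groups from pyrroles: hydroxide cleaves the vinylogous carbamate ester to 7, whose C3' is protonated by the solvent (the resulting C2'=N1' iminium is conjugated with ring A) so that CO2 leaves as carbonate.

**Step 4**
Reactants: 8 1H,1'H-2,2'-bipyrrole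
Product: 9 3,3',4,4',5,5'-hexabromo-1H,1'H-2,2'-bipyrrole (target)
Conditions: NBS (6.3 equiv), THF, −78 °C to rt, dark
Reagents that add atoms: N-bromosuccinimide, O=C1CCC(=O)N1Br
Why: Exhaustive electrophilic aromatic bromination of two π-excessive pyrrole rings, an established way to perhalogenate pyrroles and 2,2'-bipyrroles: C5 and C5' should react first, which blocks oxidative coupling, and C4, C4', C3 and C3' should follow on warming, with no strong acid generated to polymerise the substrate.

**Compound list**
1 | ethyl vinyl ether (ethoxyethene) | C=COCC | starting material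
2 | ethyl diazoacetate | CCOC(=O)C=[N+]=[N-] | starting material
3 | ethyl (1R*,2R*)-2-ethoxycyclopropane-1-carboxylate (racemic trans isomer drawn; the racemic cis isomer accompanies it and is used as well) | CCOC(=O)[C@@H]1C[C@H]1OCC | intermediate
4 | 1H-pyrrole-2-carbonitrile | N#Cc1ccc[nH]1 | starting material
5 | ethyl 2-ethoxy-5-(1H-pyrrol-2-yl)-3,4-dihydro-2H-pyrrole-4-carboxylate (not isolated; diastereomer mixture, configuration uncontrolled and irrelevant) | CCOC(=O)C1CC(OCC)N=C1c1ccc[nH]1 | intermediate
6 | ethyl 1H,1'H-2,2'-bipyrrole-3-carboxylate | CCOC(=O)c1cc[nH]c1-c1ccc[nH]1 | intermediate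
7 | sodium 1H,1'H-2,2'-bipyrrole-3-carboxylate (not isolated) | [Na+].[O-]C(=O)c1cc[nH]c1-c1ccc[nH]1 | intermediate
8 | 1H,1'H-2,2'-bipyrrole | c1c[nH]c(c1)-c1ccc[nH]1 | intermediate
9 | 3,3',4,4',5,5'-hexabromo-1H,1'H-2,2'-bipyrrole | Brc1[nH]c(-c2[nH]c(Br)c(Br)c2Br)c(Br)c1Br | target

**Step count.** Total: 4 steps. Longest linear sequence: 4 steps (1 and 2 → 3 → 6 → 8 → 9); 4 is commercial and enters at step 2.

**Steps most likely to fail, with fallbacks**

Step 2. The silylated cyclopropane may oligomerise, or the oxocarbenium ion may alkylate ring A of 4 faster than the weakly nucleophilic nitrile nitrogen captures it. The fallback builds ring B on the same nitrile by enamine chemistry. It sets out from 4. A Blaise reaction with the Reformatsky reagent from ethyl bromoacetate and Zn (excess to allow for the N–H, THF, reflux; aqueous K2CO3 work-up) should give ethyl (Z)-3-amino-3-(1H-pyrrol-2-yl)prop-2-enoate F1. A Hantzsch pyrrole synthesis of this enamino ester with aqueous chloroacetaldehyde (NaHCO3, EtOH, 60 °C) should then close ring B and come back to the route at 6.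

Step 3. Loss of CO2 from the β position may lag behind saponification, so that long heating near 190 °C degrades the electron-rich bipyrrole. The fallback avoids replacing the carboxyl group by hydrogen. It sets out from 6. KOH in aqueous EtOH at reflux, then acidification to pH 4, should give 1H,1'H-2,2'-bipyrrole-3-carboxylic acid F2. Excess Br2 in NaOAc-buffered AcOH (rt to 50 °C) should then substitute the five C–H positions and replace the carboxyl group at C3' by ipso attack and loss of CO2 (bromodecarboxylation). This arrives directly at 9 and bypasses 8.

Step 4. Oxidative coupling of the unsubstituted bipyrrole by the N-bromo reagent may compete before the α positions are blocked, or substitution may stall at the crowded C3 and C3'. The fallback moves the halogenation to the ester stage, where the acceptor on ring B makes the π-system less oxidisable. It sets out from 6. Br2 with NaOAc in AcOH should give ethyl 3',4,4',5,5'-pentabromo-1H,1'H-2,2'-bipyrrole-3-carboxylate F3. KOH in aqueous EtOH should then give 3',4,4',5,5'-pentabromo-1H,1'H-2,2'-bipyrrole-3-carboxylic acid F4. Bromodecarboxylation of F4 (Br2, NaOAc, AcOH, 50 °C) should put the sixth bromine on the carboxyl-bearing carbon and come back to the route at 9.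

**Further compounds**
F1 | step 2 | ethyl (Z)-3-amino-3-(1H-pyrrol-2-yl)prop-2-enoate | CCOC(=O)/C=C(\N)c1ccc[nH]1
F2 | step 3 | 1H,1'H-2,2'-bipyrrole-3-carboxylic acid | OC(=O)c1cc[nH]c1-c1ccc[nH]1
F3 | step 4 | ethyl 3',4,4',5,5'-pentabromo-1H,1'H-2,2'-bipyrrole-3-carboxylate | CCOC(=O)c1c(Br)c(Br)[nH]c1-c1[nH]c(Br)c(Br)c1Br
F4 | step 4 | 3',4,4',5,5'-pentabromo-1H,1'H-2,2'-bipyrrole-3-carboxylic acid | OC(=O)c1c(Br)c(Br)[nH]c1-c1[nH]c(Br)c(Br)c1Br
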